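The meeting decided to rank the warm flasks by where they stop, with the even split as the zero of the scale.

| setting | epsilon | zeta | beta | delta | Thursday's | Monday's | Wednesday's | Sunday's |
|---|---|---|---|---|---|---|---|---|
| free monomer | 0.45 M | 1 M | 1.9 M | 1.5 M | 1.5 M | 1.5 M | 2.5 M | 0.40 M |
| initiator | 30 mM | 30 mM | 30 mM | 21 mM | 8.0 mM | 30 mM | 30 mM | 20 mM |
| temperature | −35 °C | −24 °C | −35 °C | −24 °C | −40 °C | −20 °C | −40 °C | −20 °C |
| remark | run made earlier | run made earlier | run made earlier | run made earlier |  |  |  |  |
| time |  |  |  |  | 5.0 min | 5.0 min | 5.0 min | 5.0 min |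

| run | time / min | monomer in chains / % |
|---|---|---|
| epsilon | 0.833 | 0.4 |
| epsilon | 3.00 | 14.5 |
| epsilon | 5.00 | 31.1 |
| epsilon | 8.00 | 52.8 |
| epsilon | 10.0 | 63.3 |
| zeta | 0.417 | 5.3 |
| zeta | 0.833 | 13.7 |
| zeta | 1.33 | 27.8 |
| zeta | 2.50 | 48.3 |
| zeta | 5.00 | 56.1 |
| beta | 0.833 | 6.7 |
| beta | 2.00 | 21.3 |
| beta | 3.00 | 34.0 |
| beta | 5.00 | 49.0 |
| beta | 10.0 | 57.3 |
| delta | 0.417 | 5.8 |
| delta | 0.833 | 12.1 |
| delta | 1.33 | 26.4 |
| delta | 2.50 | 39.8 |
| delta | 5.00 | 46.3 |

(each reading ± 1 percentage point)

1. ranking by amount of monomer in chains, in percent of the free monomer charged, from high to low, at 5.0 min (Thursday's / Monday's / Wednesday's / Sunday's)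
2. the amount of monomer in chains, in percent of the free monomer charged of the flask you put first, at 5.0 min
3. the amount of monomer in chains, in percent of the free monomer charged of the flask you put last, at 5.0 min

I defined the stall odds as monomer in chains over the rest of the charge, taken at a run's last reading. Odds of 1 mean an even split. At −24 °C, delta stood below that at 0.862, and zeta above it at 1.28.

I then compared initiator per free monomer charged: 0.0140 for delta, 0.0300 for zeta. The odds rose with that fraction, with a read exponent of 0.516, about a half.

A colleague objected that zeta was still climbing, by 7.8 percentage points since 2.50 min. I replied that its last time is the asked time, so the reading serves as it stands.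

I therefore proposed the stall constant, the stall odds divided by the square root of the initiator fraction. Zeta gave 7.38 and delta 7.29, which I averaged to a stall constant of 7.33. Beta, at −35 °C and read at 10.0 min, gave 10.7, more than that, so the constant reads lower in the warmer runs. The flasks at −20 °C are warmer still, but I used the constant uncorrected, so I expected my shares to lean high.

For Sunday's, with fraction 0.0500, I reckoned odds of 1.64, so a share of 62.1 %. For Monday's, with fraction 0.0200, I reckoned 1.04, so 50.9 %. I committed to Sunday's above Monday's.

The colleague noted that Wednesday's and Thursday's, at −40 °C, are colder than beta, so I did not apply the constant to them. I put Thursday's last: its 8.0 mM of initiator is less than in any run.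

The forecast gives Sunday's > Monday's > Wednesday's > Thursday's, with 50 % first, against my 62.1 %, and 13 % last, and says “Sunday's versus Monday's is close”.

Sunday's gives 57.6 %, Monday's 47.6 %, and the order is Sunday's > Monday's > Wednesday's > Thursday's, with Thursday's at 11.5 %. Sunday's still holds 6.1 % of its free monomer at 5.0 min, and at 50.0 min it has 60.5 % in chains.

    free monomer + initiator → living end + monomer in chains (k = 0.00850 M⁻¹ s⁻¹, Ea = 47.0 kJ mol⁻¹)
    free monomer + monomer in chains → side product (k = 0.0150 M⁻¹ s⁻¹, Ea = 61.0 kJ mol⁻¹)
    free monomer + living end → monomer in chains + living end, rate k3*[living end]*[free monomer] (k = 1.30 M⁻¹ s⁻¹, Ea = 39.0 kJ mol⁻¹)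
    (constants at −20 °C)

Take Sunday's flask with 1.6 M of free monomer instead. Its fraction is 0.0125, so the stall constant gives odds of 0.820 and a share of 45.0 %. That flask holds 40.6 % in chains at 5.0 min.

(Readings and results stem from a simulated flask from invented constants; scatter was added.)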